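All runs stem from a simulated flask for substances that don't exist.

Add up the percentages before you open any solver.

| setting | south-east | west | flask |
|---|---|---|---|
| substrate | 0.050 M | 0.050 M | 0.050 M |
| partner | 0.0475 M | 0.0475 M | 0.0475 M |
| temperature | 25 °C | 20 °C | 25 °C |
| remark | the very flask that is asked about, followed so far | run made earlier |  |
| time |  |  | 40 h |

- south-east (time / h: bis adduct / %, substrate / %): 3.00: 3.6, 86.8; 5.00: 7.6, 80.7; 8.00: 11.9, 75.8; 15.0: 16.0, 70.0; 25.0: 18.5, 67.4; 40.0: 20.3, 65.8
- west (time / h: bis adduct / %, substrate / %): 3.00: 4.1, 91.0; 5.00: 5.0, 85.7; 8.00: 9.1, 81.1; 15.0: 14.7, 73.1; 25.0: 16.4, 69.4; 40.0: 21.0, 67.6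

(standard deviation of a reading: 1 percentage point)

- delta: change nothing and wait 40 h more
- beta: at 40 h raise the temperature by 25 K, then wait 40 h
- eta: at 40 h take out 90 % of the bis adduct then present, then wait 40 h
- gamma: at 40 h add partner, 100 % of the amount charged, then wait 40 h

- bis adduct that was removed still counts
- the earlier runs were read with a standard deviation of 1 percentage point
- additions bring no volume worth counting

- bis adduct, in percent of the substrate first charged, at 40 h
- what to do for the largest gain in bis adduct; "none" if nothing gains more than 2 percentage points (delta / beta / eta / gamma / none)
- bis adduct present, with what was taken out counted in, in percent of the substrate first charged, after beta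
- bis adduct present, with what was taken out counted in, in percent of the substrate first charged, after eta

Is anything in the south-east flask steady? Take what is neither substrate nor bis adduct as first product: 14.0 % at 15.0 h, 14.1 % at 25.0 h, 13.9 % at 40.0 h. Treat that flat reading as a steady state, made as fast as it is used. If both steps take partner, partner cancels from this balance. Substrate over first product, read at 25.0 h, is then 4.78: call this reading the selectivity factor. The west run, cooler, reads 4.89.

So multiply the substrate present by 1.21 to get the part of the charge not yet bis adduct. Substrate at 65.8 % then gives my own 20.4 % for now.

What does waiting buy? A gain of 2 percentage points needs substrate to fall 1.7 points. The south-east readings fell 2.6 points in 10.0 h, then 1.6 points in 15.0 h. Count delta as below the margin.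

What restarts substrate? By the readings, first product and bis adduct hold partner worth 54.5 % of the substrate charge, against 95.0 % supplied, yet the south-east flask crawls. Treat partner as the limiting reagent, lost somewhere unseen, and count heat and removal with waiting. Suppose a like charge takes the same fraction of substrate: 43.3 % remains, and bis adduct reaches 47.6 %.

The forecast gives 20.4 % for now, gamma as best, 20.5 % after beta and 25 % after eta: “Adding partner helps under the first two, and strongly, so gamma is best.” On eta the forecast parts from my count, which keeps removal with waiting.

The flask gives 20.2 % for now and gamma as best, gaining 27 points, with 20.6 % after beta and 20.5 % after eta. With the substrate and the time held, a partner charge of 0.0347 M or 0.0624 M moves the answer for now by 5 points.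

    substrate + partner → first product + by-product (k = 0.0240 M⁻¹ min⁻¹, Ea = 65.0 kJ mol⁻¹)
    partner + first product → bis adduct + by-product (k = 0.120 M⁻¹ min⁻¹, Ea = 68.0 kJ mol⁻¹)
    2 partner → self-condensation product (k = 0.0290 M⁻¹ min⁻¹, Ea = 76.0 kJ mol⁻¹)
    (constants at 25 °C)

Take the neighbour charged with 0.19 M of partner. Its substrate ends at 40.9 %. Carry the selectivity factor over: multiply by 1.21 and subtract from the charge, and bis adduct comes to 50.5 %. At the end that neighbour holds bis adduct at 49.1 %.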